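**Retrosynthetic overview** (germacrane numbering: ring C1–C10; C11 = isopropenyl carbon on C7, C12 = its CH2, C13 = its CH3; C14, C15 = methyls on C10, C4)

1. Target ⇒ a (1(10)Z,4Z)-germacradiene with the C3/C8 angelates and C9 acetate put on late; the 4,5-epoxide comes from C3–OH-directed peracid epoxidation and the 1,10-epoxide from C9–OH-directed VO(acac)2 epoxidation (both epoxides are cis-fused, so both ring alkenes must be Z).
2. Isopropenyl group and C9–OH ⇒ a γ-lactone (C11 as carbonyl carbon, ring oxygen on C9), opened by MeLi addition and Wittig methylenation.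
3. C6–C7 ⇒ intramolecular SN2 alkylation of the dianion of that β-hydroxy-γ-butyrolactone by the (Z)-allylic bromide at C6; this closes the ten-membered carbocycle across the lactone and sets C7. Enabling feature: C7 lies between C11 (a masked carboxyl carbon) and the cis-dioxygenated pair C8/C9, so C11–C7–C8–C9–O is the lactone of 2-deoxy-D-ribonic acid with C7 as its enolate carbon, and the Z alkenes C1=C10 and C4=C5 fold the tether C10…C6 onto the face of C7 anti to the C8 oxygen.
4. Open-chain precursor ⇒ Z-selective Wittig union at C1=C10 of a methyl ketone from 2-deoxy-D-ribono-1,4-lactone (C7–C11, C14) with a phosphonium salt (C1–C6, C15) made by copper-catalysed anti-carbomagnesiation of an (S)-propargylic alcohol.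
5. Ring order: γ-lactone (from the sugar) → ten-membered carbocycle (key step) → lactone opened → 1,10-epoxide → 4,5-epoxide.

Key step: step 14

Remark on the chemistry: β denotes the ring face that carries the isopropenyl group on C7 (ring drawn flat), and 2-deoxy-D-ribono-1,4-lactone is taken as a purchasable starting material (otherwise one Br2/H2O oxidation from 2-deoxy-D-ribose).

**Route**

Step 1
Reactants: 1 3-chloropropanoyl chloride; 2 bis(trimethylsilyl)acetylene
Product: 3 5-chloro-1-(trimethylsilyl)pent-1-yn-3-one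
Conditions: AlCl3, CH2Cl2, 0 °C
Reagents that add atoms: none
Why: Friedel–Crafts-type acylation of the bis-silyl alkyne with ipso substitution of one C–Si bond should give the silyl ynone that holds C1–C5; no stereocenter is formed.

Step 2
Reactants: 3 5-chloro-1-(trimethylsilyl)pent-1-yn-3-one
Product: 4 (3S)-5-chloro-1-(trimethylsilyl)pent-1-yn-3-ol
Conditions: RuCl[(S,S)-TsDPEN](p-cymene) (1 mol %), i-PrOH, rt
Reagents that add atoms: none
Why: Noyori asymmetric transfer hydrogenation of an alkynyl ketone, in which the alkyne takes the place of the aryl group in the six-membered hydride-transfer transition state, should set C3 as S under catalyst control.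

Step 3
Reactants: 4 (3S)-5-chloro-1-(trimethylsilyl)pent-1-yn-3-ol
Product: 5 (3S)-5-chloropent-1-yn-3-ol
Conditions: K2CO3 (cat.), MeOH, 0 °C → rt
Reagents that add atoms: none
Why: base-catalysed methanolysis of the alkynyl C–Si bond (protodesilylation) should free the terminal alkyne without touching the C3 carbinol or the primary chloride.

Step 4
Reactants: 5 (3S)-5-chloropent-1-yn-3-ol
Product: 7 (2Z,4S)-6-chloro-3-methylhex-2-ene-1,4-diol, via alkenylmagnesium alkoxide 6 (not isolated)
Conditions: MeMgBr (3.5 equiv), CuI (15 mol %), THF/Et2O, −10 °C → rt; then (CH2O)n, 0 °C → rt; aq NH4Cl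
Reagents that add atoms: methylmagnesium bromide C[Mg]Br; formaldehyde (from paraformaldehyde) C=O
Why: copper-catalysed anti-carbomagnesiation of the propargylic magnesium alkoxide puts the methyl group on C4 and magnesium on C5 cis to the carbinol carbon through a five-membered chelate, so hydroxymethylation of the alkenyl Grignard reagent with retention should give the Z alkene with C3 and C6 cis, the primary chloride being inert under these conditions.

Step 5
Reactants: 7 (2Z,4S)-6-chloro-3-methylhex-2-ene-1,4-diol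
Product: 8 (2Z,4S)-1,4-bis(tert-butyldimethylsilyloxy)-6-chloro-3-methylhex-2-ene
Conditions: t-BuMe2SiCl (2.5 equiv), imidazole, DMF, rt
Reagents that add atoms: tert-butyldimethylsilyl chloride CC(C)(C)[Si](C)(C)Cl
Why: imidazole-promoted silyl ether formation protects C3–OH and C6–OH in one operation, the primary ether being the one that can later be cleaved selectively.

Step 6
Reactants: 8 (2Z,4S)-1,4-bis(tert-butyldimethylsilyloxy)-6-chloro-3-methylhex-2-ene
Product: 9 [(3S,4Z)-3,6-bis(tert-butyldimethylsilyloxy)-4-methylhex-4-en-1-yl]triphenylphosphonium iodide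
Conditions: PPh3, NaI, i-Pr2NEt (cat.), MeCN, 80 °C
Reagents that add atoms: triphenylphosphine c1ccc(cc1)P(c1ccccc1)c1ccccc1; sodium iodide [Na+].[I-]
Why: Finkelstein exchange in the flask followed by SN2 quaternisation of the phosphine at the primary carbon C1 should give the Wittig salt, the silyl ethers and the Z alkene being inert.

Step 7
Reactants: 10 2-deoxy-D-ribono-1,4-lactone
Product: 11 (4S,5R)-4-(triethylsilyloxy)-5-[(triethylsilyloxy)methyl]oxolan-2-one
Conditions: Et3SiCl (2.4 equiv), imidazole, DMF, 0 °C → rt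
Reagents that add atoms: chlorotriethylsilane CC[Si](Cl)(CC)CC
Why: imidazole-promoted silylation of both hydroxyl groups of the sugar lactone, which already holds C8 and C9 in the absolute configuration of the target with O8 and C10 trans on the lactone ring.

Step 8
Reactants: 11 (4S,5R)-4-(triethylsilyloxy)-5-[(triethylsilyloxy)methyl]oxolan-2-one
Product: 13 (2S,3S)-5-oxo-3-(triethylsilyloxy)oxolane-2-carbaldehyde, via alkoxysulfonium chloride 12 (not isolated)
Conditions: (COCl)2, DMSO, CH2Cl2, −78 → −30 °C; then Et3N, −78 → 0 °C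
Reagents that add atoms: none
Why: Swern oxidation run directly on the bis-silyl ether, in which the primary triethylsilyl ether oxygen attacks the chlorosulfonium salt and gives up its silyl group to chloride while the secondary ether stays, should give the C10 aldehyde in one operation; the cold quench and use of the crude aldehyde limit β-elimination of the C8 silyloxy group and epimerisation at C9.

Step 9
Reactants: 13 (2S,3S)-5-oxo-3-(triethylsilyloxy)oxolane-2-carbaldehyde
Product: 14 (4S,5R)-5-(1-hydroxyethyl)-4-(triethylsilyloxy)oxolan-2-one (both carbinol epimers)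
Conditions: MeMgBr (1.1 equiv), THF, −78 °C; aq NH4Cl
Reagents that add atoms: methylmagnesium bromide C[Mg]Br
Why: Grignard addition to the aldehyde, far faster than to the lactone at −78 °C, brings in the C14 methyl group; the new carbinol centre does not matter because it is oxidised next.

Step 10
Reactants: 14 (4S,5R)-5-(1-hydroxyethyl)-4-(triethylsilyloxy)oxolan-2-one
Product: 15 (4S,5S)-5-acetyl-4-(triethylsilyloxy)oxolan-2-one
Conditions: Dess–Martin periodinane, NaHCO3, CH2Cl2, 0 °C → rt
Reagents that add atoms: none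
Why: Dess–Martin oxidation under buffered, non-basic conditions should give the α-acyloxy methyl ketone without epimerising C9 or eliminating the C8 silyloxy group.

Step 11
Reactants: 9 [(3S,4Z)-3,6-bis(tert-butyldimethylsilyloxy)-4-methylhex-4-en-1-yl]triphenylphosphonium iodide; 15 (4S,5S)-5-acetyl-4-(triethylsilyloxy)oxolan-2-one
Product: 17 (4S,5R)-5-[(2Z,5S,6Z)-5,8-bis(tert-butyldimethylsilyloxy)-6-methylocta-2,6-dien-2-yl]-4-(triethylsilyloxy)oxolan-2-one, via phosphonium ylide 16 (not isolated)
Conditions: KN(SiMe3)2 (0.98 equiv to 9), THF, −78 → 0 °C; then 15, −78 °C → rt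
Reagents that add atoms: none
Why: Wittig olefination of an α-oxygenated methyl ketone with a non-stabilised, lithium-free ylide, a combination known to place the oxygen-bearing carbon (C9) cis to the ylide alkyl group (C2), should join the fragments as the Z-trisubstituted C1=C10 alkene, carbonyl addition at −78 °C being expected to outrun enolisation.

Step 12
Reactants: 17 (4S,5R)-5-[(2Z,5S,6Z)-5,8-bis(tert-butyldimethylsilyloxy)-6-methylocta-2,6-dien-2-yl]-4-(triethylsilyloxy)oxolan-2-one
Product: 18 (4S,5R)-5-[(2Z,5S,6Z)-5-(tert-butyldimethylsilyloxy)-8-hydroxy-6-methylocta-2,6-dien-2-yl]-4-hydroxyoxolan-2-one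
Conditions: HF·pyridine, pyridine, THF, 0 °C → rt
Reagents that add atoms: none
Why: buffered fluoride desilylation cleaves the primary allylic tert-butyldimethylsilyl ether and the secondary triethylsilyl ether much faster than the secondary tert-butyldimethylsilyl ether at C3, which should free C6–OH and C8–OH only.

Step 13
Reactants: 18 (4S,5R)-5-[(2Z,5S,6Z)-5-(tert-butyldimethylsilyloxy)-8-hydroxy-6-methylocta-2,6-dien-2-yl]-4-hydroxyoxolan-2-one
Product: 20 (4S,5R)-5-[(2Z,5S,6Z)-8-bromo-5-(tert-butyldimethylsilyloxy)-6-methylocta-2,6-dien-2-yl]-4-hydroxyoxolan-2-one, via alkoxysulfonium bromide 19 (not isolated)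
Conditions: N-bromosuccinimide, Me2S, CH2Cl2, −25 → 0 °C
Reagents that add atoms: N-bromosuccinimide O=C1CCC(=O)N1Br
Why: Corey–Kim-type halogenation, in which the alkoxysulfonium salt of an allylic alcohol is displaced by bromide in an SN2 manner while that of a saturated secondary alcohol only reverts on work-up, should turn C6–OH into the allylic bromide with the Z geometry kept and leave C8–OH free.

Step 14
Reactants: 20 (4S,5R)-5-[(2Z,5S,6Z)-8-bromo-5-(tert-butyldimethylsilyloxy)-6-methylocta-2,6-dien-2-yl]-4-hydroxyoxolan-2-one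
Product: 23 bridged lactone 3β-(tert-butyldimethylsilyloxy)-8β-(triisopropylsilyloxy)-12,13-dinorgermacra-1(10)Z,4Z-dien-11,9β-olide (7αH), via dilithium enolate alkoxide 21 (not isolated), via bridged lithium alkoxide 22 (not isolated)
Conditions: LiN(SiMe3)2 (3.5 equiv), THF/DMPU (10:1), 20 added by syringe pump to 2 mM, −78 → −20 °C; then i-Pr3SiOTf, −20 → 0 °C
Reagents that add atoms: triisopropylsilyl trifluoromethanesulfonate CC(C)[Si](C(C)C)(C(C)C)OS(=O)(=O)C(F)(F)F
Why: Proposed new method: the base should form first the C8 lithium alkoxide and then the lactone enolate, and this dianion, which cannot expel its β-oxygen, should displace the allylic bromide at C6 by SN2 C-alkylation at C7; the closest known reactions are the Fráter–Seebach-type alkylation of β-hydroxy ester and β-hydroxy-γ-butyrolactone dianions with allylic halides (trans to the oxygen) and the closure of ten-membered carbocycles by intramolecular alkylation of stabilised carbanions with allylic halides, which have not been combined in a bridging macrocyclisation. The ten-membered ring closes in a 10-exo-tet mode between the α-carbon and the chain on the γ-carbon of the lactone, giving the 1,3-bridged lactone. The new stereocentre C7 is set by the lactone: the chain on C9 can only reach the enolate face on which it stands, and that face is anti to the C8 alkoxide, the face the dianion prefers in any case, so C6 ends trans to O8 and cis to C10 as in the target. The step needs C- over O-alkylation, SN2 over SN2' and ring closure over oligomerisation; a lithium enolate with a primary allylic bromide, the eight-membered ring with a quaternary centre that SN2' would cost, and high dilution with two Z alkenes folding the tether into a low-strain (Z,Z)-cyclodeca-1,5-diene should secure these. The C8 alkoxide left after closure is silylated in the same flask with a bulky group that resists 1,2-migration, so that O8 and O9 stay distinguishable once the lactone is opened.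

Step 15
Reactants: 23 bridged lactone 3β-(tert-butyldimethylsilyloxy)-8β-(triisopropylsilyloxy)-12,13-dinorgermacra-1(10)Z,4Z-dien-11,9β-olide
Product: 24 lactol 9β,11-epoxy-3β-(tert-butyldimethylsilyloxy)-8β-(triisopropylsilyloxy)-12-norgermacra-1(10)Z,4Z-dien-11-ol (anomers; in equilibrium with the 9-hydroxy-11-ketone)
Conditions: MeLi (1.2 equiv), THF, −78 °C; aq NH4Cl
Reagents that add atoms: methyllithium C[Li]
Why: addition of one equivalent of an organolithium to a γ-lactone, stopped at the lithium hemiketal that is stable at −78 °C, brings in C13; C7 cannot epimerise while the bridge is intact and the hemiketal centre is lost in the next step.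

Step 16
Reactants: 24 lactol 9β,11-epoxy-3β-(tert-butyldimethylsilyloxy)-8β-(triisopropylsilyloxy)-12-norgermacra-1(10)Z,4Z-dien-11-ol
Product: 25 3β-(tert-butyldimethylsilyloxy)-8β-(triisopropylsilyloxy)germacra-1(10)Z,4Z,11-trien-9β-ol
Conditions: Ph3PCH3Br, KN(SiMe3)2, THF, 0 °C
Reagents that add atoms: methyltriphenylphosphonium bromide C[P+](c1ccccc1)(c1ccccc1)c1ccccc1.[Br-]
Why: Wittig methylenation of the hydroxy ketone in equilibrium with the lactol turns C11 into the isopropenyl carbon and frees C9–OH, the low temperature guarding C7 against epimerisation and the bulky silyl group on O8 against migration to the transient C9 alkoxide.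

Step 17
Reactants: 25 3β-(tert-butyldimethylsilyloxy)-8β-(triisopropylsilyloxy)germacra-1(10)Z,4Z,11-trien-9β-ol
Product: 26 1β,10β-epoxy-3β-(tert-butyldimethylsilyloxy)-8β-(triisopropylsilyloxy)germacra-4Z,11-dien-9β-ol
Conditions: VO(acac)2 (5 mol %), t-BuOOH, CH2Cl2, 0 °C → rt
Reagents that add atoms: tert-butyl hydroperoxide CC(C)(C)OO
Why: vanadium-catalysed hydroxyl-directed epoxidation is confined to the allylic C1=C10 alkene of the free C9 alcohol, and because the vanadate ester needs a small O–C9–C10=C1 dihedral angle that a Z-cycloalkene reaches only with oxygen delivered to the face of the C9 oxygen, it should give the cis (β) epoxy alcohol as with medium-ring (Z)-cycloalk-2-enols, setting C1 and C10.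

Step 18
Reactants: 26 1β,10β-epoxy-3β-(tert-butyldimethylsilyloxy)-8β-(triisopropylsilyloxy)germacra-4Z,11-dien-9β-ol
Product: 27 9β-acetoxy-1β,10β-epoxy-3β-(tert-butyldimethylsilyloxy)-8β-(triisopropylsilyloxy)germacra-4Z,11-diene
Conditions: Ac2O, pyridine, DMAP (cat.), CH2Cl2, rt
Reagents that add atoms: acetic anhydride CC(=O)OC(C)=O
Why: DMAP-catalysed acetylation of the only free hydroxyl group installs the C9 acetate.

Step 19
Reactants: 27 9β-acetoxy-1β,10β-epoxy-3β-(tert-butyldimethylsilyloxy)-8β-(triisopropylsilyloxy)germacra-4Z,11-diene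
Product: 28 9β-acetoxy-1β,10β-epoxygermacra-4Z,11-diene-3β,8β-diol
Conditions: Bu4NF/AcOH (1:1), THF, rt → 40 °C
Reagents that add atoms: none
Why: fluoride cleavage of both silyl ethers, buffered with acetic acid so that the transient C8 alkoxide does not take over the neighbouring acetyl group and the epoxide is not opened, should free C3–OH and C8–OH.

Step 20
Reactants: 28 9β-acetoxy-1β,10β-epoxygermacra-4Z,11-diene-3β,8β-diol
Product: 29 9β-acetoxy-1β,10β:4α,5α-diepoxygermacr-11-ene-3β,8β-diol
Conditions: m-CPBA (1.05 equiv), NaHCO3, CH2Cl2, 0 °C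
Reagents that add atoms: 3-chloroperbenzoic acid OOC(=O)c1cccc(Cl)c1
Why: hydrogen-bond-directed peracid epoxidation (Prilezhaev reaction) of the Z-trisubstituted C4=C5 alkene by the allylic C3 hydroxyl, through the conformer that avoids A(1,3) strain with the cis carbon C6 and holds an O–C3–C4=C5 dihedral angle near 120–140°, should deliver oxygen to the α-face, trans (threo) to the C3 oxygen as with medium-ring (Z)-cycloalk-2-enols, and the directed ring alkene should react before the 1,1-disubstituted isopropenyl group.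

Step 21
Reactants: 29 9β-acetoxy-1β,10β:4α,5α-diepoxygermacr-11-ene-3β,8β-diol; 30 angelic acid
Product: 32 CNP0220329.1 9β-acetoxy-3β,8β-bis(angeloyloxy)-1β,10β:4α,5α-diepoxygermacr-11-ene, via mixed anhydride 31 (not isolated)
Conditions: 30 (6 equiv), 2,4,6-trichlorobenzoyl chloride, Et3N, toluene, rt; then 29, 80 °C
Reagents that add atoms: none
Why: Yamaguchi esterification through the mixed 2,4,6-trichlorobenzoic anhydride, run without a nucleophilic catalyst so that the Z (angelate) geometry is not lost to the tiglate, should acylate both hindered secondary hydroxyl groups (C3 and C8) and give the target.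

**Compound list**

1 | 3-chloropropanoyl chloride | ClCCC(Cl)=O | starting material
2 | bis(trimethylsilyl)acetylene | C[Si](C)(C)C#C[Si](C)(C)C | starting material
3 | 5-chloro-1-(trimethylsilyl)pent-1-yn-3-one | C[Si](C)(C)C#CC(=O)CCCl | intermediate
4 | (3S)-5-chloro-1-(trimethylsilyl)pent-1-yn-3-ol | C[Si](C)(C)C#C[C@@H](O)CCCl | intermediate
5 | (3S)-5-chloropent-1-yn-3-ol | C#C[C@@H](O)CCCl | intermediate
6 | bromomagnesium (1Z,3S)-1-(bromomagnesio)-5-chloro-2-methylpent-1-en-3-olate (not isolated) | Br[Mg]/C=C(C)\[C@@H](O[Mg]Br)CCCl | intermediate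
7 | (2Z,4S)-6-chloro-3-methylhex-2-ene-1,4-diol | OC/C=C(C)\[C@@H](O)CCCl | intermediate
8 | (2Z,4S)-1,4-bis(tert-butyldimethylsilyloxy)-6-chloro-3-methylhex-2-ene | CC(C)(C)[Si](C)(C)OC/C=C(C)\[C@@H](O[Si](C)(C)C(C)(C)C)CCCl | intermediate
9 | [(3S,4Z)-3,6-bis(tert-butyldimethylsilyloxy)-4-methylhex-4-en-1-yl]triphenylphosphonium iodide | CC(C)(C)[Si](C)(C)OC/C=C(C)\[C@@H](O[Si](C)(C)C(C)(C)C)CC[P+](c1ccccc1)(c1ccccc1)c1ccccc1.[I-] | intermediate
10 | 2-deoxy-D-ribono-1,4-lactone, (4S,5R)-4-hydroxy-5-(hydroxymethyl)oxolan-2-one | OC[C@H]1OC(=O)C[C@@H]1O | starting material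
11 | (4S,5R)-4-(triethylsilyloxy)-5-[(triethylsilyloxy)methyl]oxolan-2-one | CC[Si](CC)(CC)OC[C@H]1OC(=O)C[C@@H]1O[Si](CC)(CC)CC | intermediate
12 | dimethyl{[(2R,3S)-5-oxo-3-(triethylsilyloxy)oxolan-2-yl]methoxy}sulfonium chloride (not isolated) | C[S+](C)OC[C@H]1OC(=O)C[C@@H]1O[Si](CC)(CC)CC.[Cl-] | intermediate
13 | (2S,3S)-5-oxo-3-(triethylsilyloxy)oxolane-2-carbaldehyde | O=C[C@H]1OC(=O)C[C@@H]1O[Si](CC)(CC)CC | intermediate
14 | (4S,5R)-5-(1-hydroxyethyl)-4-(triethylsilyloxy)oxolan-2-one (both carbinol epimers) | CC(O)[C@H]1OC(=O)C[C@@H]1O[Si](CC)(CC)CC | intermediate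
15 | (4S,5S)-5-acetyl-4-(triethylsilyloxy)oxolan-2-one | CC(=O)[C@H]1OC(=O)C[C@@H]1O[Si](CC)(CC)CC | intermediate
16 | [(3S,4Z)-3,6-bis(tert-butyldimethylsilyloxy)-4-methylhex-4-en-1-ylidene]triphenylphosphorane (not isolated) | CC(C)(C)[Si](C)(C)OC/C=C(C)\[C@@H](O[Si](C)(C)C(C)(C)C)CC=P(c1ccccc1)(c1ccccc1)c1ccccc1 | intermediate
17 | (4S,5R)-5-[(2Z,5S,6Z)-5,8-bis(tert-butyldimethylsilyloxy)-6-methylocta-2,6-dien-2-yl]-4-(triethylsilyloxy)oxolan-2-one | CC(C)(C)[Si](C)(C)OC/C=C(C)\[C@@H](O[Si](C)(C)C(C)(C)C)C/C=C(C)\[C@H]1OC(=O)C[C@@H]1O[Si](CC)(CC)CC | intermediate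
18 | (4S,5R)-5-[(2Z,5S,6Z)-5-(tert-butyldimethylsilyloxy)-8-hydroxy-6-methylocta-2,6-dien-2-yl]-4-hydroxyoxolan-2-one | OC/C=C(C)\[C@@H](O[Si](C)(C)C(C)(C)C)C/C=C(C)\[C@H]1OC(=O)C[C@@H]1O | intermediate
19 | alkoxydimethylsulfonium bromide of 18 at the primary (C6) oxygen (not isolated) | C[S+](C)OC/C=C(C)\[C@@H](O[Si](C)(C)C(C)(C)C)C/C=C(C)\[C@H]1OC(=O)C[C@@H]1O.[Br-] | intermediate
20 | (4S,5R)-5-[(2Z,5S,6Z)-8-bromo-5-(tert-butyldimethylsilyloxy)-6-methylocta-2,6-dien-2-yl]-4-hydroxyoxolan-2-one | BrC/C=C(C)\[C@@H](O[Si](C)(C)C(C)(C)C)C/C=C(C)\[C@H]1OC(=O)C[C@@H]1O | intermediate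
21 | dilithium enolate alkoxide of 20 (lactone enolate at C7/C11, alkoxide at C8; not isolated) | [Li+].[Li+].BrC/C=C(C)\[C@@H](O[Si](C)(C)C(C)(C)C)C/C=C(C)\[C@H]1OC([O-])=C[C@@H]1[O-] | intermediate
22 | lithium 8β-alkoxide of the bridged lactone 3β-(tert-butyldimethylsilyloxy)-12,13-dinorgermacra-1(10)Z,4Z-dien-11,9β-olide (not isolated) | [Li+].O=C3[C@H]1C/C=C(C)\[C@@H](O[Si](C)(C)C(C)(C)C)C/C=C(C)\[C@@H](O3)[C@H]1[O-] | intermediate
23 | bridged lactone 3β-(tert-butyldimethylsilyloxy)-8β-(triisopropylsilyloxy)-12,13-dinorgermacra-1(10)Z,4Z-dien-11,9β-olide (7αH; γ-lactone with C11 carbonyl on C7 and ring oxygen on C9) | O=C3[C@H]1C/C=C(C)\[C@@H](O[Si](C)(C)C(C)(C)C)C/C=C(C)\[C@@H](O3)[C@H]1O[Si](C(C)C)(C(C)C)C(C)C | intermediate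
24 | lactol 9β,11-epoxy-3β-(tert-butyldimethylsilyloxy)-8β-(triisopropylsilyloxy)-12-norgermacra-1(10)Z,4Z-dien-11-ol (anomers) | CC3(O)[C@H]1C/C=C(C)\[C@@H](O[Si](C)(C)C(C)(C)C)C/C=C(C)\[C@@H](O3)[C@H]1O[Si](C(C)C)(C(C)C)C(C)C | intermediate
25 | 3β-(tert-butyldimethylsilyloxy)-8β-(triisopropylsilyloxy)germacra-1(10)Z,4Z,11-trien-9β-ol | C=C(C)[C@H]1C/C=C(C)\[C@@H](O[Si](C)(C)C(C)(C)C)C/C=C(C)\[C@@H](O)[C@H]1O[Si](C(C)C)(C(C)C)C(C)C | intermediate
26 | 1β,10β-epoxy-3β-(tert-butyldimethylsilyloxy)-8β-(triisopropylsilyloxy)germacra-4Z,11-dien-9β-ol | C=C(C)[C@H]1C/C=C(C)\[C@@H](O[Si](C)(C)C(C)(C)C)C[C@H]2O[C@@]2(C)[C@@H](O)[C@H]1O[Si](C(C)C)(C(C)C)C(C)C | intermediate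
27 | 9β-acetoxy-1β,10β-epoxy-3β-(tert-butyldimethylsilyloxy)-8β-(triisopropylsilyloxy)germacra-4Z,11-diene | C=C(C)[C@H]1C/C=C(C)\[C@@H](O[Si](C)(C)C(C)(C)C)C[C@H]2O[C@@]2(C)[C@@H](OC(C)=O)[C@H]1O[Si](C(C)C)(C(C)C)C(C)C | intermediate
28 | 9β-acetoxy-1β,10β-epoxygermacra-4Z,11-diene-3β,8β-diol | C=C(C)[C@H]1C/C=C(C)\[C@@H](O)C[C@H]2O[C@@]2(C)[C@@H](OC(C)=O)[C@H]1O | intermediate
29 | 9β-acetoxy-1β,10β:4α,5α-diepoxygermacr-11-ene-3β,8β-diol | C=C(C)[C@H]1C[C@@H]2O[C@]2(C)[C@@H](O)C[C@H]2O[C@@]2(C)[C@@H](OC(C)=O)[C@H]1O | intermediate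
30 | angelic acid, (2Z)-2-methylbut-2-enoic acid | C/C=C(/C)C(=O)O | starting material
31 | angelic 2,4,6-trichlorobenzoic anhydride (not isolated) | C/C=C(/C)C(=O)OC(=O)c1c(Cl)cc(Cl)cc1Cl | intermediate
32 | CNP0220329.1, 9β-acetoxy-3β,8β-bis(angeloyloxy)-1β,10β:4α,5α-diepoxygermacr-11-ene | C=C(C)[C@H]1C[C@@H]2O[C@]2(C)[C@@H](OC(=O)/C(C)=C\C)C[C@H]2O[C@@]2(C)[C@@H](OC(C)=O)[C@H]1OC(=O)/C(C)=C\C | target

**Step count and risks**

Total step count: 21. Longest linear sequence: 17 steps (steps 1–6 and 11–21); steps 7–10 are the second branch.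

Steps most likely to fail:

Step 14 (the labelled step). The ring closure of the dianion may be too slow, so that intermolecular alkylation to oligomers, O-alkylation or loss of the allylic bromide by elimination take over. The fallback uses known reactions only, sets out from ketone 15 and ylide 16 and returns at 23: the C6–C7 bond would be made between two molecules and the ring closed at C1=C10 by metathesis. Wittig methylenation of 15 (Ph3PCH3Br, KN(SiMe3)2, THF, 0 °C) would give (4S,5R)-5-(prop-1-en-2-yl)-4-(triethylsilyloxy)oxolan-2-one F1, and HF·pyridine would free its hydroxyl group to give (4S,5R)-4-hydroxy-5-(prop-1-en-2-yl)oxolan-2-one F2. Ylide 16 and paraformaldehyde would give (4S,5Z)-4,7-bis(tert-butyldimethylsilyloxy)-5-methylhepta-1,5-diene F3, which would be taken on as in steps 12 and 13 to (2Z,4S)-4-(tert-butyldimethylsilyloxy)-3-methylhepta-2,6-dien-1-ol F4 and (2Z,4S)-1-bromo-4-(tert-butyldimethylsilyloxy)-3-methylhepta-2,6-diene F5. Fráter–Seebach-type alkylation of F2 after double deprotonation (LiN(iPr)2, 2.2 equiv, THF/DMPU, −78 → −30 °C) with F5, trans to the C8 alkoxide, followed by i-Pr3SiOTf in the same flask, would give (3S,4S,5R)-3-[(2Z,4S)-4-(tert-butyldimethylsilyloxy)-3-methylhepta-2,6-dien-1-yl]-5-(prop-1-en-2-yl)-4-(triisopropylsilyloxy)oxolan-2-one F6. Ring-closing metathesis of its isopropenyl and allyl termini (second-generation Grubbs catalyst RuCl2(=CHPh)(PCy3)(H2IMes), toluene, 2 mM, 80 °C), which in a ten-membered ring can only deliver the Z alkene, would return to 23.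

Step 11. The ylide may act as a base toward ketone 15 (enolisation, epimerisation at C9, β-elimination of the C8 silyloxy group), or the Z preference may be eroded by the branched α-carbon. The fallback sets out from chloride 8 and ketone 15 and returns at 17: a Horner–Wittig olefination in two separate stages, in which the alkene geometry is fixed by separation of the adducts and not by the kinetics of the addition. Chloride 8 would be converted (LiPPh2, THF, 0 °C; then H2O2) into [(3S,4Z)-3,6-bis(tert-butyldimethylsilyloxy)-4-methylhex-4-en-1-yl]diphenylphosphine oxide F7. After lithiation (n-BuLi, THF, −78 °C) and transmetallation with CeCl3 to lower the basicity, addition to 15 would give β-hydroxy phosphine oxides; an adduct in which C2 and C9 are eclipsed when the P–C1 and C10–O bonds are syn-periplanar, such as the 1-diphenylphosphinoyl-10-hydroxy adduct F8, would be separated by chromatography. Its stereospecific syn-elimination (NaH, DMF, rt) would give 17.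

Step 20. Facial selectivity at C4=C5 may be poor in the flexible ten-membered ring if the conformer needed for hydrogen-bonded delivery to the α-face is not the reactive one, and the isopropenyl group may be epoxidised in competition. The fallback sets out from diol 28 and mixed anhydride 31 and returns at target 32: the last two steps would be exchanged and the face chosen by the reagent. Diol 28 would first be bis-angeloylated under the conditions of step 21 to give 9β-acetoxy-3β,8β-bis(angeloyloxy)-1β,10β-epoxygermacra-4Z,11-diene F9. Shi epoxidation (the fructose-derived ketone of the enantiomeric series that the spiro transition-state model assigns to the α-face of C4=C5, Oxone (2KHSO5·KHSO4·K2SO4), K2CO3, MeCN/dimethoxymethane/H2O, 0 °C) would then oxidise the trisubstituted ring alkene, which this catalyst prefers over 1,1-disubstituted and electron-poor alkenes, to give 32.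

**Further compounds**

F1 | step 14 | (4S,5R)-5-(prop-1-en-2-yl)-4-(triethylsilyloxy)oxolan-2-one | C=C(C)[C@H]1OC(=O)C[C@@H]1O[Si](CC)(CC)CC
F2 | step 14 | (4S,5R)-4-hydroxy-5-(prop-1-en-2-yl)oxolan-2-one | C=C(C)[C@H]1OC(=O)C[C@@H]1O
F3 | step 14 | (4S,5Z)-4,7-bis(tert-butyldimethylsilyloxy)-5-methylhepta-1,5-diene | CC(C)(C)[Si](C)(C)OC/C=C(C)\[C@@H](O[Si](C)(C)C(C)(C)C)CC=C
F4 | step 14 | (2Z,4S)-4-(tert-butyldimethylsilyloxy)-3-methylhepta-2,6-dien-1-ol | OC/C=C(C)\[C@@H](O[Si](C)(C)C(C)(C)C)CC=C
F5 | step 14 | (2Z,4S)-1-bromo-4-(tert-butyldimethylsilyloxy)-3-methylhepta-2,6-diene | BrC/C=C(C)\[C@@H](O[Si](C)(C)C(C)(C)C)CC=C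
F6 | step 14 | (3S,4S,5R)-3-[(2Z,4S)-4-(tert-butyldimethylsilyloxy)-3-methylhepta-2,6-dien-1-yl]-5-(prop-1-en-2-yl)-4-(triisopropylsilyloxy)oxolan-2-one | O=C1O[C@H](C(C)=C)[C@@H](O[Si](C(C)C)(C(C)C)C(C)C)[C@@H]1C/C=C(C)\[C@@H](O[Si](C)(C)C(C)(C)C)CC=C
F7 | step 11 | [(3S,4Z)-3,6-bis(tert-butyldimethylsilyloxy)-4-methylhex-4-en-1-yl]diphenylphosphine oxide | CC(C)(C)[Si](C)(C)OC/C=C(C)\[C@@H](O[Si](C)(C)C(C)(C)C)CCP(=O)(c1ccccc1)c1ccccc1
F8 | step 11 | 1-diphenylphosphinoyl-10-hydroxy adduct of F7 and 15 (a diastereomer that eliminates to the Z alkene) | C[C@@](O)([C@@H](C[C@H](O[Si](C)(C)C(C)(C)C)/C(C)=C\CO[Si](C)(C)C(C)(C)C)P(=O)(c1ccccc1)c1ccccc1)[C@H]1OC(=O)C[C@@H]1O[Si](CC)(CC)CC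
F9 | step 20 | 9β-acetoxy-3β,8β-bis(angeloyloxy)-1β,10β-epoxygermacra-4Z,11-diene | C=C(C)[C@H]1C/C=C(C)\[C@@H](OC(=O)/C(C)=C\C)C[C@H]2O[C@@]2(C)[C@@H](OC(C)=O)[C@H]1OC(=O)/C(C)=C\C
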